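The constants used here are assumed; the run is a simulation.

The easy step is J ⇌ X, and I reckon my next run from it: which flask to repeat, and how much Q to spend on it.

- south-west: Q 0.20 mM; temperature 95 °C; time 3.0 min
- south: Q 0.20 mM; temperature 80 °C; time 3.0 min

    J ⇌ X (K1 = 0.347, k1 = 1.17 s⁻¹, Ea1 = 81.0 kJ mol⁻¹, ΔH1 = −24.0 kJ mol⁻¹)
    L ⇌ E (K2 = 0.41, k2 = 0.789 s⁻¹, Ea2 = 72.0 kJ mol⁻¹, ΔH2 = 10.0 kJ mol⁻¹)
    X ⇌ L (K3 = 1.21, k3 = 0.0668 s⁻¹, Ea3 = 100 kJ mol⁻¹, ΔH3 = −15.0 kJ mol⁻¹)
    Q ⇌ J, rate k4*(cs4 - [J]) while solid is left; crystals form when [J] > cs4 (cs4 = 0.10 mM, k4 = 0.161 s⁻¹)
    (constants at 80 °C)

- given per volume of solution although it is solid: Q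
- at 80 °C the constants are as listed, elsewhere as the activation energies and enthalpies make them
- at the start none of Q is in solution
- what has only dissolved of Q counts as not reacted

- the best flask by amount of X, in percent of the Q charged; "all alike" if 1.5 percentage points covers them all (south-west / south / all alike)
- amount of X at the end, in percent of the Q charged, south-west
- amount of X at the end, in percent of the Q charged, south

I divide the forward rate of J ⇌ X by its back rate. The rate constant cancels, time drops out, and K[J]/[X] is left, where K is that step's equilibrium constant at the flask's temperature. In south-west this step relaxes in 0.0383 s, faster than the 1.28 s of X ⇌ L and short against the 3.0 min allowed, so I set the ratio to one and take [X] = K[J], which is thermodynamic control of this step.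

While solid Q lasts, J stands near its solubility s, which I hold at the given value in both flasks because no enthalpy is given for it. With C the Q charged, the X share is then K·s/C, which is 17.3 % in south. I carry this as Y, the saturation share. In south-west, heating lowers K to 0.249, so Y there is 12.4 %.

Y needs solid to remain, so I add up what J, X, L and E hold at balance: 0.194 mM in south and 0.161 mM in south-west. Both are less than the 0.20 mM charged. So I repeat south, and I charge no more Q than this, since C stands below the line in Y.

The forecast takes the same balance: south is best, with 12.4 % in south-west and 17.3 % in south, and in its words “the cooler south flask gives more X”.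

The simulation gives south as best, with 12.4 % in south-west and 17.3 % in south. In south at 3.00 min, J stands at 50.0 % of the charge, and Q is still there at 3.22 %. South's answer has moved by 5 points at a charge of 0.281 mM, and Y at that charge is 12.3 %, which is 5 percentage points below south.

For a flask like south-west kept at 120 °C, Y is 7.55 %. The simulation gives 7.55 %, with Q at 33.9 % at 3.00 min.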